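**Strategy**

The route rests on disconnecting ring A across C4–C5 and C1=C10. The ring is nothing more than a ring B ketone carbon (C10), its only enolisable α-carbon (C5, C9 being quaternary) and the six carbons of mesityl oxide (C1–C4 and the gem-dimethyl pair). One annulation, Mukaiyama–Michael addition followed by aldol condensation, forms both bonds, closes ring A, sets C5 and places the alkene at C1=C10. Its precursor is the trimethylsilyl enol ether of (2S,3S)-2-allyl-2,3-dimethylcyclohexanone, made by asymmetric methyl addition and enolate methylation. The C2 carbonyl is then removed, and the allyl group is elaborated by cross-metathesis, auxiliary-controlled allylation at C13, B-alkyl Suzuki coupling with a bromobutenolide and sulfation.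

Key step: step 5

**Assumptions**

- Atom numbers are those of the target: ring A is C1–C5 plus C10, ring B is C5–C10, the side chain is C11–C16, and C13 carries the CH2O carbon. The target is (5R,8S,9S,13S).
- The target is drawn as the free hydrogen sulfate and is made in that form; it is best kept cold and dilute, or stored as its sodium salt.
- The sense of induction of the copper–diphosphine catalyst in step 3 is assigned by analogy with unsubstituted cyclohexenone; should a trial run show the opposite sense, the mirror-image ligand is used.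

**Route**

Step 1
Reactants: 1 cyclohex-2-en-1-one
Product: 2 2-iodocyclohex-2-en-1-one
Conditions: I2, pyridine, CH2Cl2, 0 °C → rt
Reagents that add atoms: iodine, II
Why: α-Iodination of an enone by conjugate addition of pyridine, iodination of the resulting enolate and elimination of pyridine, a standard entry to 2-iodocycloalkenones.

Step 2
Reactants: 2 2-iodocyclohex-2-en-1-one; 3 allyltributylstannane
Product: 4 2-(prop-2-en-1-yl)cyclohex-2-en-1-one
Conditions: PdCl2(PhCN)2 (5 mol %), AsPh3 (10 mol %), CuI (10 mol %), NMP, rt → 50 °C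
Reagents that add atoms: allyltributylstannane (3), C=CC[Sn](CCCC)(CCCC)CCCC
Why: Stille coupling of an α-iodoenone, in which AsPh3 and CuI speed up transmetalation so that the allyl group should be transferred to C2 without attack on the enone.

Step 3
Reactants: 4 2-(prop-2-en-1-yl)cyclohex-2-en-1-one
Product: 6 (2S,3S)-2,3-dimethyl-2-(prop-2-en-1-yl)cyclohexan-1-one, via bromomagnesium enolate 5 (not isolated)
Conditions: MeMgBr, CuBr·SMe2 (5 mol %), (R)-1-[(S)-2-(diphenylphosphino)ferrocenyl]ethyldicyclohexylphosphine (6 mol %), t-BuOMe, −78 °C; then MeI, DMPU, −78 → 0 °C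
Reagents that add atoms: methylmagnesium bromide, C[Mg]Br; iodomethane, CI
Why: Copper-catalysed asymmetric conjugate addition of a Grignard reagent to an α-substituted cyclohexenone sets C8 through the chiral diphosphine–copper complex and gives a regiodefined magnesium enolate, which is methylated anti to the pseudoaxial C8 methyl so that the two methyl groups end up trans and C9 becomes quaternary with the allyl group cis to the C8 methyl.

Step 4
Reactants: 6 (2S,3S)-2,3-dimethyl-2-(prop-2-en-1-yl)cyclohexan-1-one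
Product: 7 {[(5S,6S)-5,6-dimethyl-6-(prop-2-en-1-yl)cyclohex-1-en-1-yl]oxy}trimethylsilane
Conditions: Me3SiOTf, Et3N, CH2Cl2, 0 °C; non-aqueous work-up, used at once
Reagents that add atoms: trimethylsilyl trifluoromethanesulfonate, C[Si](C)(C)OS(=O)(=O)C(F)(F)F
Why: Soft enolisation and O-silylation of a ketone, in which the quaternary C9 allows only the C5=C10 enol ether and the amine base cannot epimerise C8.

Step 5
Reactants: 7 {[(5S,6S)-5,6-dimethyl-6-(prop-2-en-1-yl)cyclohex-1-en-1-yl]oxy}trimethylsilane; 8 mesityl oxide (4-methylpent-3-en-2-one)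
Product: 10 (4aR,7S,8S)-4,4,7,8-tetramethyl-8-(prop-2-en-1-yl)-4,4a,5,6,7,8-hexahydronaphthalen-2(3H)-one, via 1,5-diketone 9 (not isolated)
Conditions: 8, TiCl4 (1.1 equiv), CH2Cl2, −78 °C, then 7; H2O work-up; crude 9, TsOH·H2O (10 mol %), benzene, reflux, Dean–Stark
Reagents that add atoms: mesityl oxide (8), CC(C)=CC(C)=O
Why: TiCl4 activates mesityl oxide and C5 of the silyl enol ether attacks its β,β-dimethyl carbon through an open transition state, giving after loss of Me3SiCl the 1,5-diketone 9 (bond C4–C5); TsOH then enolises the new methyl ketone toward C1, which adds to the C10 carbonyl, and dehydration gives the C1=C10 enone. The closest known reaction type is the TiCl4-mediated Mukaiyama–Michael addition of ketone silyl enol ethers to mesityl oxide followed by acid-catalysed intramolecular aldol condensation, a standard 4,4-dimethylcyclohexenone annulation. Ring A closes in the 6-(enolendo)-exo-trig mode, and because C9 is quaternary the ring B ketone can enolise only toward C5 and only one six-membered aldol is available, so the regiochemistry is fixed by the substrate. The one new stereocentre, C5, is set in the addition: the equatorial C8 methyl holds the half-chair in which the C9 allyl is pseudoaxial, so the bulky TiCl4-bound acceptor should approach C5 from the opposite face, leaving H-5 cis to C11 and the new substituent equatorial in 9. The step needs this facial selectivity and needs C5 (α to the ketone in 9, γ to it in 10) not to equilibrate, which is served by addition at −78 °C, by catalytic acid with azeotropic water removal stopped at full conversion, and by removal of the carbonyl in the next step.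

Step 6
Reactants: 10 (4aR,7S,8S)-4,4,7,8-tetramethyl-8-(prop-2-en-1-yl)-4,4a,5,6,7,8-hexahydronaphthalen-2(3H)-one
Product: 11 (1S,2S,4aR)-1,2,5,5-tetramethyl-1-(prop-2-en-1-yl)-1,2,3,4,4a,5,6,7-octahydronaphthalene
Conditions: LiAlH4, AlCl3 (1:3), Et2O, 0 °C → rt
Reagents that add atoms: none
Why: Mixed-hydride (chloroalane) hydrogenolysis of an enone, in which 1,2-reduction gives an allylic aluminium alkoxide that ionises to the C2–C1–C10 allyl cation and takes hydride at the unhindered secondary C2 and not at C10 (tertiary, between C9 and C5), so the C1=C10 alkene should stay in place and C5 ceases to be epimerisable.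

Step 7
Reactants: 12 (4S)-4-benzyl-1,3-oxazolidin-2-one; 13 acryloyl chloride (prop-2-enoyl chloride)
Product: 15 (4S)-4-benzyl-3-(prop-2-enoyl)-1,3-oxazolidin-2-one, via N-bromomagnesio oxazolidinone 14 (not isolated)
Conditions: MeMgBr, THF, 0 °C; then 13, −78 → 0 °C
Reagents that add atoms: acryloyl chloride (13), C=CC(=O)Cl
Why: N-Acylation of a metalated oxazolidinone, for which the bromomagnesium salt is chosen because it acylates cleanly with acryloyl chloride and causes little anionic polymerisation of the acrylimide.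

Step 8
Reactants: 11 (1S,2S,4aR)-1,2,5,5-tetramethyl-1-(prop-2-en-1-yl)-1,2,3,4,4a,5,6,7-octahydronaphthalene; 15 (4S)-4-benzyl-3-(prop-2-enoyl)-1,3-oxazolidin-2-one
Product: 16 (4S)-4-benzyl-3-[(2E)-4-[(1S,2S,4aR)-1,2,5,5-tetramethyl-1,2,3,4,4a,5,6,7-octahydronaphthalen-1-yl]but-2-enoyl]-1,3-oxazolidin-2-one
Conditions: 15 (2.5 equiv), second-generation Hoveyda–Grubbs catalyst RuCl2(=CH-2-iPrOC6H4)(H2IMes) (5 mol %), CH2Cl2, 40 °C
Reagents that add atoms: (4S)-4-benzyl-3-(prop-2-enoyl)-1,3-oxazolidin-2-one (15), C=CC(=O)N1[C@@H](Cc2ccccc2)COC1=O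
Why: Olefin cross-metathesis of an unhindered terminal alkene with an electron-poor acryloyl partner is selective for the E cross product and joins C12 to C13, while the trisubstituted C1=C10 alkene next to the quaternary C9 should be inert to the Ru=CHR catalyst.

Step 9
Reactants: 16 (4S)-4-benzyl-3-[(2E)-4-[(1S,2S,4aR)-1,2,5,5-tetramethyl-1,2,3,4,4a,5,6,7-octahydronaphthalen-1-yl]but-2-enoyl]-1,3-oxazolidin-2-one
Product: 17 (4S)-4-benzyl-3-{4-[(1S,2S,4aR)-1,2,5,5-tetramethyl-1,2,3,4,4a,5,6,7-octahydronaphthalen-1-yl]butanoyl}-1,3-oxazolidin-2-one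
Conditions: H2 (1 atm), RhCl(PPh3)3 (10 mol %), benzene/EtOH, rt
Reagents that add atoms: none
Why: Homogeneous hydrogenation with RhCl(PPh3)3 reduces the accessible disubstituted C12=C13 alkene and should leave the hindered trisubstituted C1=C10 alkene neither reduced nor isomerised, which Pd/C would not guarantee.

Step 10
Reactants: 17 (4S)-4-benzyl-3-{4-[(1S,2S,4aR)-1,2,5,5-tetramethyl-1,2,3,4,4a,5,6,7-octahydronaphthalen-1-yl]butanoyl}-1,3-oxazolidin-2-one
Product: 19 (4S)-4-benzyl-3-[(2R)-2-{2-[(1S,2S,4aR)-1,2,5,5-tetramethyl-1,2,3,4,4a,5,6,7-octahydronaphthalen-1-yl]ethyl}pent-4-enoyl]-1,3-oxazolidin-2-one, via sodium Z-enolate 18 (not isolated)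
Conditions: NaN(SiMe3)2, THF, −78 °C; then allyl iodide, −78 → −40 °C
Reagents that add atoms: allyl iodide (3-iodoprop-1-ene), C=CCI
Why: Evans asymmetric alkylation, in which the chelated Z-enolate is attacked by allyl iodide on the face opposite the C4 benzyl group of the (S)-auxiliary, setting C13 in the configuration of the target with the allyl group as C14–C16 and the imide carbonyl as the future CH2O carbon.

Step 11
Reactants: 19 (4S)-4-benzyl-3-[(2R)-2-{2-[(1S,2S,4aR)-1,2,5,5-tetramethyl-1,2,3,4,4a,5,6,7-octahydronaphthalen-1-yl]ethyl}pent-4-enoyl]-1,3-oxazolidin-2-one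
Product: 20 (2R)-2-{2-[(1S,2S,4aR)-1,2,5,5-tetramethyl-1,2,3,4,4a,5,6,7-octahydronaphthalen-1-yl]ethyl}pent-4-en-1-ol
Conditions: LiBH4, H2O (1 equiv), Et2O, 0 °C
Reagents that add atoms: none
Why: Reductive cleavage of an N-acyl oxazolidinone at the exocyclic carbonyl gives the primary alcohol without epimerising C13 and returns the auxiliary.

Step 12
Reactants: 20 (2R)-2-{2-[(1S,2S,4aR)-1,2,5,5-tetramethyl-1,2,3,4,4a,5,6,7-octahydronaphthalen-1-yl]ethyl}pent-4-en-1-ol
Product: 21 tert-butyl(dimethyl){[(2R)-2-{2-[(1S,2S,4aR)-1,2,5,5-tetramethyl-1,2,3,4,4a,5,6,7-octahydronaphthalen-1-yl]ethyl}pent-4-en-1-yl]oxy}silane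
Conditions: t-BuMe2SiCl, imidazole, DMF, rt
Reagents that add atoms: tert-butyldimethylsilyl chloride, CC(C)(C)[Si](C)(C)Cl
Why: Silylation of a primary alcohol, so that the hydroxyl neither consumes borane nor interferes with the coupling in the next step.

Step 13
Reactants: 21 tert-butyl(dimethyl){[(2R)-2-{2-[(1S,2S,4aR)-1,2,5,5-tetramethyl-1,2,3,4,4a,5,6,7-octahydronaphthalen-1-yl]ethyl}pent-4-en-1-yl]oxy}silane; 22 4-bromofuran-2(5H)-one
Product: 24 4-[(4S)-4-({[tert-butyl(dimethyl)silyl]oxy}methyl)-6-[(1S,2S,4aR)-1,2,5,5-tetramethyl-1,2,3,4,4a,5,6,7-octahydronaphthalen-1-yl]hexyl]furan-2(5H)-one, via B-alkyl-9-borabicyclononane 23 (not isolated)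
Conditions: 9-BBN (0.5 M in THF), 0 °C → rt; then 22, PdCl2(dppf) (5 mol %), AsPh3 (10 mol %), K3PO4 (3 M aq), DMF, rt
Reagents that add atoms: 4-bromofuran-2(5H)-one (22), O=C1C=C(Br)CO1
Why: 9-BBN hydroborates only the terminal alkene in the anti-Markovnikov sense (boron on C16), and B-alkyl Suzuki–Miyaura coupling with the vinylogous acyl bromide then forms the C16–butenolide bond under mild aqueous phosphate that the butenolide, the silyl ether and the C1=C10 alkene should tolerate.

Step 14
Reactants: 24 4-[(4S)-4-({[tert-butyl(dimethyl)silyl]oxy}methyl)-6-[(1S,2S,4aR)-1,2,5,5-tetramethyl-1,2,3,4,4a,5,6,7-octahydronaphthalen-1-yl]hexyl]furan-2(5H)-one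
Product: 25 4-[(4S)-4-(hydroxymethyl)-6-[(1S,2S,4aR)-1,2,5,5-tetramethyl-1,2,3,4,4a,5,6,7-octahydronaphthalen-1-yl]hexyl]furan-2(5H)-one
Conditions: HF·pyridine, pyridine, THF, 0 °C → rt
Reagents that add atoms: none
Why: Fluoride-mediated cleavage of a primary silyl ether under buffered conditions that should neither isomerise the C1=C10 alkene nor open or deconjugate the butenolide.

Step 15
Reactants: 25 4-[(4S)-4-(hydroxymethyl)-6-[(1S,2S,4aR)-1,2,5,5-tetramethyl-1,2,3,4,4a,5,6,7-octahydronaphthalen-1-yl]hexyl]furan-2(5H)-one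
Product: 27 (2S)-5-(5-oxo-2,5-dihydrofuran-3-yl)-2-{2-[(1S,2S,4aR)-1,2,5,5-tetramethyl-1,2,3,4,4a,5,6,7-octahydronaphthalen-1-yl]ethyl}pentyl hydrogen sulfate (target), via pyridinium alkyl sulfate 26 (not isolated)
Conditions: SO3·pyridine, pyridine, rt; then sulfonic acid cation-exchange resin (H+ form), MeOH/H2O, 0 °C
Reagents that add atoms: sulfur trioxide–pyridine complex, O=S(=O)([O-])[n+]1ccccc1
Why: O-Sulfation of a primary alcohol with the mild SO3·pyridine complex gives the pyridinium alkyl sulfate, and a brief cold cation exchange should release the hydrogen sulfate without touching the alkene or the lactone.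

**Compound list**

1 | cyclohex-2-en-1-one | O=C1C=CCCC1 | starting material
2 | 2-iodocyclohex-2-en-1-one | O=C1C(I)=CCCC1 | intermediate
3 | allyltributylstannane | C=CC[Sn](CCCC)(CCCC)CCCC | starting material
4 | 2-(prop-2-en-1-yl)cyclohex-2-en-1-one | O=C1C(CC=C)=CCCC1 | intermediate
5 | bromomagnesium (3S)-3-methyl-2-(prop-2-en-1-yl)cyclohex-1-en-1-olate | C[C@H]1CCCC(O[Mg]Br)=C1CC=C | intermediate
6 | (2S,3S)-2,3-dimethyl-2-(prop-2-en-1-yl)cyclohexan-1-one | C[C@H]1CCCC(=O)[C@@]1(C)CC=C | intermediate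
7 | {[(5S,6S)-5,6-dimethyl-6-(prop-2-en-1-yl)cyclohex-1-en-1-yl]oxy}trimethylsilane | C[C@H]1CCC=C(O[Si](C)(C)C)[C@@]1(C)CC=C | intermediate
8 | mesityl oxide (4-methylpent-3-en-2-one) | CC(C)=CC(C)=O | starting material
9 | (2S,3S,6R)-2,3-dimethyl-6-(2-methyl-4-oxopentan-2-yl)-2-(prop-2-en-1-yl)cyclohexan-1-one | C[C@H]1CC[C@H](C(C)(C)CC(C)=O)C(=O)[C@@]1(C)CC=C | intermediate
10 | (4aR,7S,8S)-4,4,7,8-tetramethyl-8-(prop-2-en-1-yl)-4,4a,5,6,7,8-hexahydronaphthalen-2(3H)-one | C[C@H]1CC[C@H]2C(=CC(=O)CC2(C)C)[C@@]1(C)CC=C | intermediate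
11 | (1S,2S,4aR)-1,2,5,5-tetramethyl-1-(prop-2-en-1-yl)-1,2,3,4,4a,5,6,7-octahydronaphthalene | C[C@H]1CC[C@H]2C(=CCCC2(C)C)[C@@]1(C)CC=C | intermediate
12 | (4S)-4-benzyl-1,3-oxazolidin-2-one | O=C1N[C@@H](Cc2ccccc2)CO1 | starting material
13 | acryloyl chloride | C=CC(=O)Cl | starting material
14 | N-bromomagnesio (4S)-4-benzyl-1,3-oxazolidin-2-one | O=C1N([Mg]Br)[C@@H](Cc2ccccc2)CO1 | intermediate
15 | (4S)-4-benzyl-3-(prop-2-enoyl)-1,3-oxazolidin-2-one | C=CC(=O)N1[C@@H](Cc2ccccc2)COC1=O | intermediate
16 | (4S)-4-benzyl-3-[(2E)-4-(decalinyl)but-2-enoyl]-1,3-oxazolidin-2-one, decalinyl = (1S,2S,4aR)-1,2,5,5-tetramethyl-1,2,3,4,4a,5,6,7-octahydronaphthalen-1-yl | C[C@H]1CC[C@H]2C(=CCCC2(C)C)[C@@]1(C)C/C=C/C(=O)N1[C@@H](Cc2ccccc2)COC1=O | intermediate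
17 | (4S)-4-benzyl-3-[4-(decalinyl)butanoyl]-1,3-oxazolidin-2-one (same decalinyl group) | C[C@H]1CC[C@H]2C(=CCCC2(C)C)[C@@]1(C)CCCC(=O)N1[C@@H](Cc2ccccc2)COC1=O | intermediate
18 | sodium Z-enolate of 17 | C[C@H]1CC[C@H]2C(=CCCC2(C)C)[C@@]1(C)CC/C=C(\O[Na])N1[C@@H](Cc2ccccc2)COC1=O | intermediate
19 | (4S)-4-benzyl-3-[(2R)-2-[2-(decalinyl)ethyl]pent-4-enoyl]-1,3-oxazolidin-2-one | C[C@H]1CC[C@H]2C(=CCCC2(C)C)[C@@]1(C)CC[C@H](CC=C)C(=O)N1[C@@H](Cc2ccccc2)COC1=O | intermediate
20 | (2R)-2-[2-(decalinyl)ethyl]pent-4-en-1-ol | C[C@H]1CC[C@H]2C(=CCCC2(C)C)[C@@]1(C)CC[C@H](CC=C)CO | intermediate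
21 | tert-butyldimethylsilyl ether of 20 | C[C@H]1CC[C@H]2C(=CCCC2(C)C)[C@@]1(C)CC[C@H](CC=C)CO[Si](C)(C)C(C)(C)C | intermediate
22 | 4-bromofuran-2(5H)-one | O=C1C=C(Br)CO1 | starting material
23 | B-alkyl-9-borabicyclo[3.3.1]nonane from 21 (boron on C16) | C[C@H]1CC[C@H]2C(=CCCC2(C)C)[C@@]1(C)CC[C@H](CCCB1C2CCCC1CCC2)CO[Si](C)(C)C(C)(C)C | intermediate
24 | 4-[(4S)-4-({[tert-butyl(dimethyl)silyl]oxy}methyl)-6-(decalinyl)hexyl]furan-2(5H)-one | C[C@H]1CC[C@H]2C(=CCCC2(C)C)[C@@]1(C)CC[C@H](CCCC1=CC(=O)OC1)CO[Si](C)(C)C(C)(C)C | intermediate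
25 | 4-[(4S)-4-(hydroxymethyl)-6-(decalinyl)hexyl]furan-2(5H)-one | C[C@H]1CC[C@H]2C(=CCCC2(C)C)[C@@]1(C)CC[C@H](CCCC1=CC(=O)OC1)CO | intermediate
26 | pyridinium salt of the C13 hydroxymethyl sulfate | C[C@H]1CC[C@H]2C(=CCCC2(C)C)[C@@]1(C)CC[C@H](CCCC1=CC(=O)OC1)COS(=O)(=O)[O-].c1cc[nH+]cc1 | intermediate
27 | (2S)-5-(5-oxo-2,5-dihydrofuran-3-yl)-2-{2-[(1S,2S,4aR)-1,2,5,5-tetramethyl-1,2,3,4,4a,5,6,7-octahydronaphthalen-1-yl]ethyl}pentyl hydrogen sulfate | C[C@H]1CC[C@H]2C(=CCCC2(C)C)[C@@]1(C)CC[C@H](CCCC1=CC(=O)OC1)COS(=O)(=O)O | target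

**Step count and risk**

Total step count: 15. Longest linear sequence: 14 steps (steps 1–6 and 8–15; step 7 is a one-step side branch).

The three steps most likely to fail:

Step 5. What may go wrong: loss of the C5 configuration by acid-catalysed enolisation of the ring ketone in 9 or dienolisation of 10 during the hot condensation, on top of incomplete facial control in the addition. The fallback takes the ring closure out of the acid regime. It sets out from 1,5-diketone 9, which is isolated by chromatography after the TiCl4 stage. LiN(iPr)2 in THF at −78 °C should deprotonate the unhindered methyl group and give the methyl-ketone lithium enolate F1, which adds to the C10 carbonyl on warming to −20 °C. A cold NH4Cl quench should give the ring A β-hydroxy ketone F2 (tertiary C10 alcohol, either C10 epimer). Dehydration with methyl N-(triethylammoniosulfonyl)carbamate (Burgess reagent) in benzene at 50 °C can only run toward C1, because C9 carries no hydrogen, and comes back to the route at enone 10 without an acid or base able to reach H-5.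

Step 6. What may go wrong: hydride capture at C10 instead of C2, proton loss from the allyl cation to dienes, or hydroalumination of the terminal alkene. The fallback sets out from enone 10. Luche 1,2-reduction (NaBH4, CeCl3·7H2O, MeOH, 0 °C) should give the allylic alcohol F3 (both C2 epimers usable), and Ac2O, pyridine and DMAP the allylic acetate F4. With Pd(PPh3)4 (5 mol %) and LiBHEt3 in THF at rt, zerovalent palladium ionises the acetate and hydride is delivered to the less hindered C2 terminus of the π-allyl complex under neutral conditions. The fallback comes back to the route at diene 11.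

Step 3. What may go wrong: insufficient enantioselectivity of methyl transfer to the α-substituted enone, or enolate equilibration and methylation at C6 during trapping. The fallback sets C8 on the parent enone and introduces the two C9 substituents in the order allyl, then methyl. It sets out from cyclohex-2-en-1-one 1. Me2Zn, Cu(OTf)2 (2 mol %) and the (S)-BINOL-derived bis[(R)-1-phenylethyl]amine phosphoramidite in toluene at −30 °C should give the zinc enolate methylzinc (3S)-3-methylcyclohex-1-en-1-olate F5. Allyl acetate and Pd(PPh3)4 (2 mol %) then give the trans ketone (2R,3S)-3-methyl-2-(prop-2-en-1-yl)cyclohexan-1-one F6. Me3SiCl, NaI and Et3N in MeCN should give the more substituted trimethylsilyl enol ether F7; MeLi in THF at 0 °C releases the lithium enolate F8, and MeI methylates it anti to the C8 methyl exactly as in step 3. The fallback comes back to the route at ketone 6, and stannane 3 is then not needed.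

**Further compounds**

F1 | step 5 | lithium enolate of the methyl ketone of 9 | C[C@H]1CC[C@H](C(C)(C)CC(=C)O[Li])C(=O)[C@@]1(C)CC=C
F2 | step 5 | (4aR,7S,8S)-8a-hydroxy-4,4,7,8-tetramethyl-8-(prop-2-en-1-yl)octahydronaphthalen-2(1H)-one, C10 epimers | C[C@H]1CC[C@H]2C(O)(CC(=O)CC2(C)C)[C@@]1(C)CC=C
F3 | step 6 | (4aR,7S,8S)-4,4,7,8-tetramethyl-8-(prop-2-en-1-yl)-2,3,4,4a,5,6,7,8-octahydronaphthalen-2-ol, C2 epimers | C[C@H]1CC[C@H]2C(=CC(O)CC2(C)C)[C@@]1(C)CC=C
F4 | step 6 | acetate of F3 | C[C@H]1CC[C@H]2C(=CC(OC(C)=O)CC2(C)C)[C@@]1(C)CC=C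
F5 | step 3 | methylzinc (3S)-3-methylcyclohex-1-en-1-olate | C[C@H]1CCCC(O[Zn]C)=C1
F6 | step 3 | (2R,3S)-3-methyl-2-(prop-2-en-1-yl)cyclohexan-1-one | C[C@H]1CCCC(=O)[C@@H]1CC=C
F7 | step 3 | trimethyl{[(3S)-3-methyl-2-(prop-2-en-1-yl)cyclohex-1-en-1-yl]oxy}silane | C[C@H]1CCCC(O[Si](C)(C)C)=C1CC=C
F8 | step 3 | lithium (3S)-3-methyl-2-(prop-2-en-1-yl)cyclohex-1-en-1-olate | C[C@H]1CCCC(O[Li])=C1CC=C
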